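The chain is numbered C1 (lactone carbonyl) to C20; the ring oxygen joins C1 and C5. The route rests on cutting C11–C12 and on the hidden twofold symmetry of C5–C11: with C5 and C11 as acyl carbons, the anti C7/C9 diol folds into the symmetric dilactone (1R,5R)-2,6-dioxabicyclo[3.3.1]nonane-3,7-dione, made by double Baeyer–Villiger cleavage of norbornane-2,5-dione. In the key step nonylmagnesium bromide adds to one of the two homotopic lactone carbonyls (C11–C12); the persistent lactolate masks C11 while a dioxinone dienolate opens the second ring at C5. One flask thus gives the whole C1–C20 skeleton, with O7–H and O9–H freed to direct both syn reductions.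

Key step: step 2

Remark: 1 (sold as the precursor of chiral norbornadiene ligands), 4 (ether solution) and 5 are taken as purchased; 8 is written open-chain although its δ-hydroxy ketone units may rest partly as cyclic hemiketals, and the lactol carbon of 6 is left unassigned because it is lost on work-up.

Step 1
Reactants: 1 (1R,4R)-bicyclo[2.2.1]heptane-2,5-dione
Product: 3 (1R,5R)-2,6-dioxabicyclo[3.3.1]nonane-3,7-dione, via keto lactone 2 (not isolated)
Conditions: mCPBA (3 equiv), NaHCO3, CH2Cl2, 0 °C to 40 °C
Reagents that add atoms: mCPBA (3-chloroperoxybenzoic acid), O=C(OO)c1cccc(Cl)c1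
Why: Double Baeyer–Villiger oxidation: at each strained ring ketone the bridgehead carbon (the more substituted neighbour) migrates to oxygen with retention, so that the C7–C11 and C9–C5 bonds are cut, O7 and O9 are installed on the former bridgeheads and the two stereocentres of 1 are carried unchanged into the anti C7/C9 pattern of 3; no new stereocentre is formed.

Step 2
Reactants: 3 (1R,5R)-2,6-dioxabicyclo[3.3.1]nonane-3,7-dione; 4 nonylmagnesium bromide; 5 2,2,6-trimethyl-4H-1,3-dioxin-4-one
Product: 8 6-[(4R,6R)-4,6-dihydroxy-2,8-dioxoheptadecyl]-2,2-dimethyl-4H-1,3-dioxin-4-one, via magnesium lactolate 6 (not isolated), via lithium dienolate 7 (not isolated)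
Conditions: 4 (1.0 equiv, added slowly), THF, −78 °C; then 7 (3 equiv, from 5 and LiN(iPr)2, THF, −78 °C) by cannula, −78 °C; AcOH, −78 °C
Reagents that add atoms: none
Why: Nucleophilic acyl addition of the Grignard reagent to one of the two homotopic lactone carbonyls of 3 forms C11–C12 and stops at the tetrahedral magnesium lactolate 6, which should persist at −78 °C and mask C11 while the γ-carbon of dienolate 7 is acylated by the second lactone carbonyl (C4–C5, Claisen type), excess 7 absorbing the acidic keto-dioxinone; the cold acidic quench then releases both ketones and both hydroxyls. The closest known reaction types are the mono-addition of organomagnesium or organolithium reagents to δ-lactones to give lactols, and the γ-acylation of this dienolate by acyl donors. No ring is closed (both lactone rings are opened by acyl–oxygen cleavage) and no stereocentre is created: C7 and C9 keep the configuration of 3 because their C–O bonds are untouched. The step needs reaction of 4 at one lactone only, which is served by the twofold symmetry (either carbonyl gives the same product), by the single equivalent of 4 and by the anionic charge of 6. It also needs C11 to stay at the ketal level during the second addition, which the low temperature and the cold quench should secure.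

Step 3
Reactants: 8 6-[(4R,6R)-4,6-dihydroxy-2,8-dioxoheptadecyl]-2,2-dimethyl-4H-1,3-dioxin-4-one
Product: 9 6-[(2R,4R,6S,8S)-2,4,6,8-tetrahydroxyheptadecyl]-2,2-dimethyl-4H-1,3-dioxin-4-one
Conditions: Et2BOMe (2.5 equiv), THF/MeOH 4:1, −78 °C; NaBH4 (3 equiv), −78 °C; AcOH, then MeOH co-evaporation
Reagents that add atoms: none
Why: Double Narasaka–Prasad reduction: each free hydroxyl forms an O–BEt2 chelate with the carbonyl β to it (O9 with C11, O7 with C5) and external hydride adds axially to each half-chair chelate, which sets C11 syn to C9 (11S) and C5 syn to C7 (5R) in one operation, the dioxinone being inert to NaBH4 at −78 °C.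

Step 4
Reactants: 9 6-[(2R,4R,6S,8S)-2,4,6,8-tetrahydroxyheptadecyl]-2,2-dimethyl-4H-1,3-dioxin-4-one
Product: 11 (6R)-4-hydroxy-6-[(2R,4S,6S)-2,4,6-trihydroxypentadecyl]-5,6-dihydro-2H-pyran-2-one, via acylketene 10 (not isolated)
Conditions: toluene (0.005 M), 110 °C
Reagents that add atoms: none
Why: Thermal retro-[4+2] cleavage of the dioxinone expels acetone to give acylketene 10, which is captured intramolecularly by the C5 hydroxyl (six-membered ring; the other hydroxyls would need eight-membered or larger rings) to give the β-keto-δ-lactone that rests as its enol 11; no stereocentre is touched.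

Compound list
1 | (1R,4R)-bicyclo[2.2.1]heptane-2,5-dione | O=C1C[C@H]2C[C@@H]1CC2=O | starting material
2 | (1R,5R)-2-oxabicyclo[3.2.1]octane-3,6-dione (keto lactone, not isolated) | O=C1C[C@H]2C[C@H](CC2=O)O1 | intermediate
3 | (1R,5R)-2,6-dioxabicyclo[3.3.1]nonane-3,7-dione | O=C1C[C@H]2C[C@H](CC(=O)O2)O1 | intermediate
4 | nonylmagnesium bromide | CCCCCCCCC[Mg]Br | starting material
5 | 2,2,6-trimethyl-4H-1,3-dioxin-4-one | CC1=CC(=O)OC(C)(C)O1 | starting material
6 | bromomagnesium (1R,5R)-3-nonyl-7-oxo-2,6-dioxabicyclo[3.3.1]nonan-3-olate (magnesium lactolate, not isolated) | CCCCCCCCCC1(O[Mg]Br)C[C@H]2C[C@H](CC(=O)O2)O1 | intermediate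
7 | lithium 2,2-dimethyl-6-methylidene-6H-1,3-dioxin-4-olate (lithium dienolate, not isolated) | C=C1C=C(O[Li])OC(C)(C)O1 | intermediate
8 | 6-[(4R,6R)-4,6-dihydroxy-2,8-dioxoheptadecyl]-2,2-dimethyl-4H-1,3-dioxin-4-one | CCCCCCCCCC(=O)C[C@H](O)C[C@@H](O)CC(=O)CC1=CC(=O)OC(C)(C)O1 | intermediate
9 | 6-[(2R,4R,6S,8S)-2,4,6,8-tetrahydroxyheptadecyl]-2,2-dimethyl-4H-1,3-dioxin-4-one | CCCCCCCCC[C@H](O)C[C@H](O)C[C@@H](O)C[C@@H](O)CC1=CC(=O)OC(C)(C)O1 | intermediate
10 | (5R,7R,9S,11S)-5,7,9,11-tetrahydroxy-3-oxoicos-1-en-1-one (acylketene, not isolated) | CCCCCCCCC[C@H](O)C[C@H](O)C[C@@H](O)C[C@@H](O)CC(=O)C=C=O | intermediate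
11 | (6R)-4-hydroxy-6-[(2R,4S,6S)-2,4,6-trihydroxypentadecyl]-5,6-dihydro-2H-pyran-2-one | CCCCCCCCC[C@H](O)C[C@H](O)C[C@@H](O)C[C@@H]1CC(O)=CC(=O)O1 | target

Total step count: 4. Longest linear sequence: 4 steps (1 to 3 to 8 to 9 to 11).

Steps most likely to fail

Step 2. The Grignard reagent may add at both lactone carbonyls, the basic reagents may trigger β-elimination of the acyloxy group next to an enolisable methylene, or the lactolate may collapse early and expose the C11 ketone to the dienolate. The fallback sets out from 3 and replaces the lactolate by the more persistent chelated intermediate of a Weinreb ketone synthesis. Both rings of 3 are opened with Me(MeO)NH·HCl and AlMe3 (CH2Cl2, 0 °C to room temperature) to give (3R,5R)-3,5-dihydroxy-N1,N7-dimethoxy-N1,N7-dimethylheptanediamide F1. The anti diol is tied with 2,2-dimethoxypropane and PPTS as 2,2'-[(4R,6R)-2,2-dimethyl-1,3-dioxane-4,6-diyl]bis(N-methoxy-N-methylacetamide) F2, which has no acyloxy leaving group. One equivalent of 4 (THF, 0 °C) then gives the chelated bromomagnesium hemiaminal salt F3. In the same flask, dienolate 7 (−78 °C) is acylated by the second amide and, after quench, gives 6-{3-[(4R,6R)-2,2-dimethyl-6-(2-oxoundecyl)-1,3-dioxan-4-yl]-2-oxopropyl}-2,2-dimethyl-4H-1,3-dioxin-4-one F4. Aqueous acetic acid at room temperature removes the acetonide, and the route is rejoined at 8.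

Step 3. Hemiketal formation may withhold a carbonyl from its boron chelate, or hydride delivery at C5 may lose facial selectivity because the acidic C4 methylene lets the keto-dioxinone enolise. The fallback sets out from 8 and takes C5 out of the hydride reduction altogether. Heating 8 in toluene (110 °C) gives the acylketene (7R,9R)-7,9-dihydroxy-3,5,11-trioxoicos-1-en-1-one F5, which closes through the enol oxygen of the C5 ketone to 4-hydroxy-6-[(2R,4R)-2,4-dihydroxy-6-oxopentadecyl]-2H-pyran-2-one F6. Et2BOMe and NaBH4 (−78 °C) then reduce the single remaining β-hydroxy ketone to 4-hydroxy-6-[(2R,4S,6S)-2,4,6-trihydroxypentadecyl]-2H-pyran-2-one F7. C5 is set last by catalytic enantioselective hydrogenation of the ring C5=C6 bond (H2, [Ru(OAc)2(MeO-BIPHEP)], HBF4, MeOH), a reaction known for 6-alkyl-4-hydroxy-2-pyranones. The ligand enantiomer that leads to 6R would first be identified in a trial run on 4-hydroxy-6-methyl-2H-pyran-2-one. The route is rejoined at 11.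

Step 4. The acylketene may be captured between molecules (oligomeric esters) or by one of the remote hydroxyls, or the polyol may dissolve poorly in hot toluene. The fallback sets out from 9 and uses ionic ring opening instead of the ketene. K2CO3 in MeOH at room temperature opens the dioxinone to methyl (5R,7R,9S,11S)-5,7,9,11-tetrahydroxy-3-oxoicosanoate F8. This ester lactonises onto the C5 hydroxyl under the same conditions, and acidification with dilute HCl rejoins the route at 11.

Further compounds
F1 | step 2 | (3R,5R)-3,5-dihydroxy-N1,N7-dimethoxy-N1,N7-dimethylheptanediamide | CON(C)C(=O)C[C@H](O)C[C@@H](O)CC(=O)N(C)OC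
F2 | step 2 | 2,2'-[(4R,6R)-2,2-dimethyl-1,3-dioxane-4,6-diyl]bis(N-methoxy-N-methylacetamide) | CON(C)C(=O)C[C@H]1C[C@H](CC(=O)N(C)OC)OC(C)(C)O1
F3 | step 2 | chelated bromomagnesium hemiaminal salt from F2 and 4 | CCCCCCCCCC(O[Mg]Br)(N(C)OC)C[C@H]1C[C@H](CC(=O)N(C)OC)OC(C)(C)O1
F4 | step 2 | 6-{3-[(4R,6R)-2,2-dimethyl-6-(2-oxoundecyl)-1,3-dioxan-4-yl]-2-oxopropyl}-2,2-dimethyl-4H-1,3-dioxin-4-one | CCCCCCCCCC(=O)C[C@H]1C[C@H](CC(=O)CC2=CC(=O)OC(C)(C)O2)OC(C)(C)O1
F5 | step 3 | (7R,9R)-7,9-dihydroxy-3,5,11-trioxoicos-1-en-1-one | CCCCCCCCCC(=O)C[C@H](O)C[C@@H](O)CC(=O)CC(=O)C=C=O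
F6 | step 3 | 4-hydroxy-6-[(2R,4R)-2,4-dihydroxy-6-oxopentadecyl]-2H-pyran-2-one | CCCCCCCCCC(=O)C[C@H](O)C[C@@H](O)CC1=CC(O)=CC(=O)O1
F7 | step 3 | 4-hydroxy-6-[(2R,4S,6S)-2,4,6-trihydroxypentadecyl]-2H-pyran-2-one | CCCCCCCCC[C@H](O)C[C@H](O)C[C@@H](O)CC1=CC(O)=CC(=O)O1
F8 | step 4 | methyl (5R,7R,9S,11S)-5,7,9,11-tetrahydroxy-3-oxoicosanoate | CCCCCCCCC[C@H](O)C[C@H](O)C[C@@H](O)C[C@@H](O)CC(=O)CC(=O)OC
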